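The ratio of two rates has no time in it: divide the rate of the left-handed product by that of the right-handed product, and whatever both steps share falls out, so with the same free catalyst a ratio read in one flask can travel to the next.

| flask | left-handed substrate | right-handed substrate | solid reagent | free catalyst | racemization catalyst | remark | time |
|---|---|---|---|---|---|---|---|
| spring | 0.046 M | 0.046 M | 1 equiv | 0.5 mol% | 0.5 mol% | run made earlier |  |
| flask | 0.046 M | 0.046 M | 2.00 equiv | 0.5 mol% | 0.5 mol% |  | 5.0 h |

spring run (percent of the left-handed substrate and right-handed substrate together charged)

| time / min | left-handed product / % | right-handed product / % | left-handed substrate / % |
|---|---|---|---|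
| 20.0 | 1.7 | 0.8 | 48.2 |
| 40.0 | 5.3 | 2.5 | 46.6 |
| 50.0 | 6.8 | 3.4 | 45.6 |
| 80.0 | 13.1 | 5.4 | 40.7 |
| 90.0 | 15.2 | 6.0 | 39.3 |

(each reading ± 0.3 percentage points)

- free catalyst is single-handed; left-handed substrate and right-handed substrate are mirror images of each other, charged as a racemate, each of them at the stated concentration
- solid, in amounts per volume of the solution: solid reagent
- at the start none of the solid reagent is in solution
- an excess is the difference of the two amounts in percent of their sum
- an excess is below zero if the other one leads

- left-handed product and right-handed product together, in percent of the left-handed substrate and right-handed substrate charged together, at 5.0 h
- excess of left-handed product over right-handed product in the product at 5.0 h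
- whether the exchange between left-handed substrate and right-handed substrate keeps pace with the reaction: how far the product's excess at 5.0 h gets from its value without exchange to its value with instant exchange (above 80 % keeps pace, below 20 % hardly takes part, else lags behind)

Build the flask up, starting with the main step, each substrate left to itself. The two latest spring readings, summed to weigh down the scatter, give a reading of 2.48: this is s, the selectivity factor, left-handed product formed per right-handed product formed at equal [left-handed substrate] and [right-handed substrate]. The rate ratio is s times [left-handed substrate]/[right-handed substrate], so the earliest product carries an excess of s less one over s plus one, 42.6 %. With this step by itself the left-handed substrate goes faster, and the excess sinks as the ratio of the substrates sinks.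

Now add the exchange. At 90.0 min in the spring run, without exchange, the left-handed substrate would stand at 34.8 % and the right-handed at 44.0 %. Yet the reading is 39.3 %, and the balance leaves 39.5 % for the right-handed substrate. While the gap stays as narrow as that, the rate ratio stays at s, so my reckoning is an excess of 42.6 % and an exchange that keeps pace.

Last comes the solid reagent. If each product takes one reagent, the 2.00 equiv of the flask match both substrates together, while the 1 equiv of the spring run match half of them. If both steps draw on the same reagent, it falls out of s, so it can move y without moving the excess that s gives. Since s holds no time, I commit to no y of my own.

The forecast gives a y of 78 %, an excess of 42 % and an exchange that keeps pace, and its words on the reagent are conditional: “If so, extra solid adds little”.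

The flask gives 68.3 %, an excess of 42.3 %, and an exchange that keeps pace, 93 % of the way up from the 25.1 % without exchange.

    partner + racemization catalyst → spent catalyst (k = 0.767 L mol⁻¹ min⁻¹)
    solid reagent ⇌ partner, rate k2*(cs2 - [partner]) while solid is left; crystals form when [partner] > cs2 (solubility = 23.0 mM, k = 0.0185 min⁻¹)
    partner + free catalyst + left-handed substrate → free catalyst + left-handed product (k = 2600 L² mol⁻² min⁻¹)
    partner + free catalyst + right-handed substrate → free catalyst + right-handed product (k = 1020 L² mol⁻² min⁻¹)
    left-handed substrate + racemization catalyst ⇌ right-handed substrate + racemization catalyst, rate k5*[racemization catalyst]*[left-handed substrate] forward; the back reaction follows from the equilibrium constant (k = 639 L mol⁻¹ min⁻¹)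

By 2.50 h the flask had reacted 36.7 %, and the second stretch added 32 percentage points, less than the first. Split by s, the flask's product gives 48.7 % of left-handed product, and the flask holds 48.6 %. In the neighbour flask with 0.500 equiv of solid reagent, product reaches 24.9 %; s gives 17.7 % of left-handed product, and that flask holds 17.8 %.

The runs are simulated for substances that don't exist; noise was put on by code.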